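A product curve that bends is easily read as a substrate running out, but anything that slows the reaction bends it too. So we look for a number that ignores such slowing.

| setting | theta | zeta | eta | flask |
|---|---|---|---|---|
| left-handed substrate | 20 mM | 20 mM | 30 mM | 20 mM |
| right-handed substrate | 20 mM | 20 mM | 30 mM | 20 mM |
| reagent | 80 mM | 80 mM | 80 mM | 80.0 mM |
| free catalyst | 12 µM | 12 µM | 12 µM | 12 µM |
| racemization catalyst | 20 µM | 20 µM | 20 µM | 20 µM |
| added ligand | 21 µM | 48 µM | 32 µM | 32 µM |
| remark | run made earlier | run made earlier | run made earlier |  |
| time |  |  |  | 25 min |

| run | time / min | left-handed product / % | right-handed product / % |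
|---|---|---|---|
| theta | 1.33 | 4 | 0 |
| theta | 2.00 | 6 | 1 |
| theta | 3.00 | 7 | 0 |
| theta | 4.00 | 12 | 3 |
| theta | 6.00 | 13 | 1 |
| theta | 10.0 | 21 | 4 |
| theta | 15.0 | 27 | 0 |
| zeta | 2.00 | 2 | 2 |
| zeta | 4.00 | 10 | 0 |
| zeta | 6.00 | 13 | 3 |
| zeta | 8.00 | 19 | 0 |
| zeta | 10.0 | 21 | 0 |
| zeta | 12.0 | 20 | 1 |
| zeta | 15.0 | 26 | 6 |
| eta | 1.33 | 5 | 0 |
| eta | 4.00 | 11 | 0 |
| eta | 8.00 | 18 | 3 |
| eta | 10.0 | 16 | 2 |
| eta | 15.0 | 27 | 2 |

(readings scatter by 2 percentage points)

* left-handed product and right-handed product together, in percent of the left-handed substrate and right-handed substrate charged together, at 25 min
* excess of left-handed product over right-handed product in the product at 25 min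
* whether the exchange between left-handed substrate and right-handed substrate keeps pace with the reaction: how far the product's excess at 25 min gets from its value without exchange to its value with instant exchange (above 80% keeps pace, below 20% hardly takes part, else lags behind)

- free catalyst is single-handed; left-handed substrate and right-handed substrate are mirror images of each other, charged as a racemate, each of them at the stated concentration
- an excess is the difference of the two amounts in percent of their sum
- an excess is below zero if the other one leads

Suppose each product forms at its own rate constant times its own substrate, times a term for catalyst and reagent that the two share. That shared term cancels in the ratio of the two rates, which leaves the ratio of the constants times the ratio of the substrates. Pooled over the theta, zeta and eta runs, left-handed over right-handed product is 9.93. With the substrates held equal by exchange, we take this reading as the selectivity factor, the ratio of the two rate constants. If exchange held the two substrates equal, the product's excess would stay at the factor less one over the factor plus one, 81.7%.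

Without exchange the two substrates drift apart, and the same readings mean something else. At 15.0 min the three runs average 26.7% left-handed product, which leaves 46.6% of the left-handed substrate. Right-handed product there averages 2.67%, each reading good to 2 percentage points. Taken without exchange, the fractions of the two substrates left give a factor of 13.9, and that describes these readings as well as 9.93 does with exchange. So the readings do not choose between the two. Racemization catalyst stands in the flask at 20 µM, as in the runs, and on that judgement we commit to an excess near 81.7% in the flask, with exchange keeping pace.

The forecast gives a yield of 44%, an excess of 72%, and exchange that hardly takes part: “exchange looks negligible in every run”. We part from it on the excess and the pace.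

The flask gives a yield of 42.3% and an excess of 80.3%, and exchange keeps pace, getting 95% of the way.

    reagent + free catalyst + left-handed substrate → free catalyst + left-handed product (k = 64000 M⁻² min⁻¹)
    reagent + free catalyst + right-handed substrate → free catalyst + right-handed product (k = 6800 M⁻² min⁻¹)
    left-handed substrate + racemization catalyst ⇌ right-handed substrate + racemization catalyst, rate k3*[racemization catalyst]*[left-handed substrate] forward; the back reaction follows from the equilibrium constant (k = 35000 M⁻¹ min⁻¹)
    free catalyst + added ligand ⇌ idle complex (K = 14000 M⁻¹, k = 3500 M⁻¹ min⁻¹)

At 25.0 min in the flask, the two substrates relax towards each other by exchange with a half-life of 0.495 min, far shorter than the half-life of 20 min of the left-handed substrate by its reaction to product. The substrates stand at 28.5% and 29.1%, and our factor of 9.93 had given 81.7%. In the neighbour flask with 320 mM of reagent, reagent sits in the shared term, so the factor again gives 81.7%. That flask reaches a yield of 89.3% with an excess of 78.9%.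

(Readings and results come from a simulation for an exercise, and the scatter is random.)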